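Look at the tail of the target curve first. You asked me for a quick number, and I found the tail gave me one.

| setting | violet | ochre | green | red | noon | dusk | summer | spring |
|---|---|---|---|---|---|---|---|---|
| starting material | 0.20 mM | 0.10 mM | 0.40 mM | 0.20 mM | 0.20 mM (in portions, 3, over 12 min) | 0.20 mM | 0.20 mM (fed, over 12 min) | 0.20 mM |
| reagent | 0.80 mM | 0.80 mM | 0.80 mM | 1.6 mM | 0.800 mM | 0.800 mM (fed, over 12 min) | 0.800 mM | 0.800 mM |
| remark | run made earlier | run made earlier | run made earlier | run made earlier | first portion at the start, last at 12 min | all else is in the flask from the start; the feed brings no volume worth counting | all else is in the flask from the start; the feed brings no volume worth counting | everything together at the start |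
| time |  |  |  |  | 15 min | 15 min | 15 min | 15 min |

| run | time / min | target / % | side product A / % |
|---|---|---|---|
| violet | 0.667 | 21.8 | 12.3 |
| violet | 1.00 | 22.9 | 15.5 |
| violet | 1.50 | 22.0 | 15.9 |
| violet | 2.50 | 17.9 | 18.9 |
| violet | 4.00 | 12.0 | 19.5 |
| violet | 6.00 | 6.4 | 19.1 |
| violet | 10.0 | 1.5 | 19.2 |
| ochre | 1.33 | 29.2 | 19.9 |
| ochre | 2.00 | 26.2 | 22.0 |
| ochre | 3.00 | 19.8 | 23.0 |
| ochre | 5.00 | 9.8 | 23.7 |
| ochre | 8.00 | 3.9 | 23.1 |
| ochre | 12.0 | 1.8 | 22.4 |
| ochre | 20.0 | 0 | 23.0 |
| green | 2.50 | 12.9 | 14.0 |
| green | 5.00 | 5.6 | 14.2 |
| green | 8.00 | 1.8 | 14.5 |
| green | 10.0 | 2.1 | 13.7 |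
| green | 12.0 | 1.1 | 13.8 |
| green | 15.0 | 1.1 | 13.5 |
| green | 20.0 | 0.1 | 13.8 |
| red | 4.00 | 4.7 | 12.1 |
| red | 8.00 | 0 | 12.9 |
| red | 10.0 | 0.1 | 13.0 |
| red | 15.0 | 0.5 | 13.9 |
| red | 20.0 | 0.8 | 13.9 |

(each reading ± 0.5 percentage points)

- percentages count the starting material that a species holds: one side product B or side product C counts as two
- the numbers in the tables scatter with a standard deviation of 0.5 percentage points
- steps thought possible: 2 starting material -> side product B; reagent + target -> over-reaction product; starting material + reagent -> target; starting material -> side product A; starting material + target -> side product C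

- the best flask by share of target in target plus side product A; "all alike" if 1.5 percentage points covers them all (noon / dusk / summer / spring / all alike)
- share of target in target plus side product A at the end, noon
- share of target in target plus side product A at the end, dusk
- share of target in target plus side product A at the end, summer
- share of target in target plus side product A at the end, spring

I wrote target as a fraction of the charge. Past the peak, I compared violet with ochre, which held half of violet's starting material but the same reagent:

violet: 0.294 min⁻¹
ochre: 0.325 min⁻¹

Violet's reagent stood at 4.00 times its starting material, so I took reagent as nearly constant and read the loss as pseudo-first-order in target. From the mean I took the target lifetime, the time in which target standing in the flask falls by a factor e at this reagent charge: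

lifetime = 3.23 min

Spring is violet's recipe, so I carried violet's peak reading, 22.9% at 1.00 min, forward to 15 min:

spring target = 0.301%

Against violet's side product A, 19.2%, that made a share of 1.54%.

Noon's last portion enters at 12 min, and the target standing then keeps this fraction:

keep = 0.395

That portion is a third of the charge, and ochre at 3.00 min was my nearest simulated flask. So I expected 6.60% of target beside ochre's 23.7% of side product A, a share of 21.8%. I reckoned neither summer nor dusk.

Your forecast named noon: noon 27%, dusk 1%, summer 22.5%, spring 2%, with “target is almost gone” in spring. My noon stood below its figure.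

Noon came out best at 25.1%, with dusk 0.704%, summer 19.2% and spring 1.73%. At its end target was being made at 0.183 of the rate at which it was used up. Noon held 3.25% of target just before the last portion, and keep turns that into 1.28% of the 8.82% at the end. By this reckoning the last portion supplied the other 7.53%.

    2 starting material → side product B (k = 88.0 M⁻¹ s⁻¹)
    reagent + target → over-reaction product (k = 8.20 M⁻¹ s⁻¹)
    starting material + reagent → target (k = 18.0 M⁻¹ s⁻¹)
    starting material → side product A (k = 0.00670 s⁻¹)
    starting material + target → side product C (k = 22.0 M⁻¹ s⁻¹)

For noon read at 25 min, the lifetime carries 8.82% forward to 0.399%. The computed flask held 0.477% of target, a share of 1.77%.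

(The runs are calculated for substances that don't exist.)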